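The whole side chain is cut back to a single carbon–boron bond at position 4 of ring A, the 2,4-disubstituted oxazole. The feature exploited is the pattern of the chain C1 (on ring A) to C6: carbinols C1, C3 and C4 of like sense, methylene C2, and C5 of opposite sense beside methyl C6. One diol of twofold symmetry on boron can therefore set all four centres in one telescoped run of five boronate homologations, because at C5 methyl enters as the nucleophile and boron becomes the oxygen. The precursor is 2-methyloxazol-4-ylboronic acid esterified with (R,R)-1,2-dicyclohexylethane-1,2-diol; its 2-methyl group later carries ring B.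

Key step: step 2

Assumption: boronates of the (R,R) diol are taken to give (αS)-chlorides (Cl > C > B > H) on ZnCl2-promoted homologation, the sense known for (R,R)-butane-2,3-diol esters; 5-bromooxazole is taken to be purchasable.

Step 1
Reactants: 1 4-bromo-2-methyloxazole; 2 (1R,2R)-1,2-dicyclohexylethane-1,2-diol
Product: 5 (4R,5R)-4,5-dicyclohexyl-2-(2-methyloxazol-4-yl)-1,3,2-dioxaborolane, via (2-methyloxazol-4-yl)magnesium chloride 3 (not isolated), via chloromagnesium triisopropoxy(2-methyloxazol-4-yl)borate 4 (not isolated)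
Conditions: iPrMgCl·LiCl, THF, −20 → 0 °C; B(OiPr)3, −78 °C → rt; 2, AcOH, rt
Reagents that add atoms: triisopropyl borate, CC(C)OB(OC(C)C)OC(C)C
Why: Bromine–magnesium exchange on the electron-poor 4-bromooxazole, borylation of the aryl magnesium species and acid-promoted transesterification with the diol should give the cyclic boronate without a free boronic acid stage; no stereocentre is formed and those of the diol are untouched.

Step 2
Reactants: 5 (4R,5R)-4,5-dicyclohexyl-2-(2-methyloxazol-4-yl)-1,3,2-dioxaborolane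
Product: 15 (2S,3R,4S,6R)-3,4,6-tris(benzyloxy)-6-(2-methyloxazol-4-yl)hexan-2-ol, via C1 chloroboronate 6 (not isolated), via C1 benzyloxyboronate 7 (not isolated), via C2 methylene boronate 8 (not isolated), via C3 chloroboronate 9 (not isolated), via C3 benzyloxyboronate 10 (not isolated), via C4 chloroboronate 11 (not isolated), via C4 benzyloxyboronate 12 (not isolated), via C5 chloroboronate 13 (not isolated), via C5 methylboronate 14 (not isolated)
Conditions: telescoped, crude boronates taken on after NH4Cl/pentane work-up: (a) CH2Cl2, n-BuLi, THF, −100 °C; ZnCl2, → 0 °C; BnOLi (excess), THF/DMSO, 0 °C → rt; (b) ICH2Cl, n-BuLi, THF, −78 °C → rt; (c) and (d) as (a); (e) CH2Cl2, n-BuLi, THF, −100 °C; ZnCl2, → rt; MeMgBr, −78 °C → rt; (f) H2O2, NaOH, THF/H2O, 0 °C → rt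
Reagents that add atoms: dichloromethane, ClCCl; chloroiodomethane, ClCI; benzyl alcohol (used as BnOLi), OCc1ccccc1; methylmagnesium bromide, C[Mg]Br; hydrogen peroxide, OO
Why: In each cycle the lithium carbenoid adds to boron to give a transient tetracoordinate borate and a ZnCl2-assisted 1,2-shift of the carbon ligand expels chloride; benzyloxide or the methyl magnesium reagent then adds to boron and a second 1,2-shift displaces the remaining chloride with inversion, and alkaline H2O2 finally exchanges boron for hydroxyl with retention. This is the Matteson asymmetric homologation of chiral diol boronic esters, known for aryl and alkoxyalkyl boronates, and no ring is closed. At C1, C3 and C4 the (R,R) diol directs the first shift to the (S)-chloride, and its inversion by benzyloxide gives three ethers of like sense. At C5 the same director again gives the (S)-chloride, methyl replaces chloride with inversion and oxygen then takes the place of boron, so the C5 oxygen has the opposite sense and is the only free hydroxyl. The step needs boron capture of the carbenoid to outrun metalation of the ring A 2-methyl group and C5–H, which the Lewis-acidic trigonal boron at −100 °C should secure. It also needs the labile heterobenzylic C1 chloride to keep its configuration, which ZnCl2 sequestration of chloride and immediate substitution should secure.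

Step 3
Reactants: 15 (2S,3R,4S,6R)-3,4,6-tris(benzyloxy)-6-(2-methyloxazol-4-yl)hexan-2-ol; 16 5-bromooxazole
Product: 19 (2S,3R,4S,6R)-3,4,6-tris(benzyloxy)-6-[2-(oxazol-5-ylmethyl)oxazol-4-yl]hexan-2-ol, via dilithiated alcohol 17 (not isolated), via oxazol-2-ylmethylzinc chloride 18 (not isolated)
Conditions: LiNEt2 (2.3 equiv, from HNEt2/n-BuLi), THF, −78 °C; ZnCl2, −78 → 0 °C; 16, Pd(OAc)2 (cat.), SPhos, 25–50 °C; NH4Cl aq
Reagents that add atoms: none
Why: The first equivalent of amide base only forms the C5 alkoxide and the second, through amine-mediated equilibration (lateral lithiation of a 2-methyloxazole), gives the 2-lithiomethyl species, whose transmetalation to zinc and Negishi cross-coupling with the bromide through zerovalent palladium should form the bond from the methylene to C5 of ring B; no stereocentre takes part.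

Step 4
Reactants: 19 (2S,3R,4S,6R)-3,4,6-tris(benzyloxy)-6-[2-(oxazol-5-ylmethyl)oxazol-4-yl]hexan-2-ol; 20 palmitoyl chloride
Product: 21 (2S,3R,4S,6R)-3,4,6-tris(benzyloxy)-6-[2-(oxazol-5-ylmethyl)oxazol-4-yl]hexan-2-yl hexadecanoate
Conditions: pyridine, DMAP (cat.), CH2Cl2, 0 °C → rt
Reagents that add atoms: none
Why: DMAP-catalysed acylation (nucleophilic acyl substitution) of the only free hydroxyl leaves the C5–O bond and its configuration untouched, and the benzyl ethers and both oxazoles are inert to the acid chloride under these conditions.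

Step 5
Reactants: 21 (2S,3R,4S,6R)-3,4,6-tris(benzyloxy)-6-[2-(oxazol-5-ylmethyl)oxazol-4-yl]hexan-2-yl hexadecanoate
Product: 22 (2S,3S,4S,6R)-3,4,6-trihydroxy-6-[2-(oxazol-5-ylmethyl)oxazol-4-yl]hexan-2-yl hexadecanoate
Conditions: H2 (1 atm), Pd(OH)2/C, EtOAc, rt
Reagents that add atoms: none
Why: Catalytic hydrogenolysis of the three benzyl ethers runs under neutral conditions that should leave the ester, both oxazoles and the four stereocentres untouched and offer neither acid nor base to drive acyl migration to the C4 hydroxyl.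

Compound list
1 | 4-bromo-2-methyloxazole | Cc1nc(Br)co1 | starting material
2 | (1R,2R)-1,2-dicyclohexylethane-1,2-diol | O[C@H](C1CCCCC1)[C@H](O)C1CCCCC1 | starting material
3 | (2-methyloxazol-4-yl)magnesium chloride (LiCl complex) | Cc1nc([Mg]Cl)co1 | intermediate
4 | chloromagnesium triisopropoxy(2-methyloxazol-4-yl)borate | Cc1nc(co1)[B-](OC(C)C)(OC(C)C)OC(C)C.[Mg+]Cl | intermediate
5 | (4R,5R)-4,5-dicyclohexyl-2-(2-methyloxazol-4-yl)-1,3,2-dioxaborolane | Cc1nc(B2O[C@H](C3CCCCC3)[C@@H](C3CCCCC3)O2)co1 | intermediate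
6 | (4R,5R)-2-[(S)-chloro(2-methyloxazol-4-yl)methyl]-4,5-dicyclohexyl-1,3,2-dioxaborolane | Cc1nc(co1)[C@@H](Cl)B1O[C@H](C2CCCCC2)[C@@H](C2CCCCC2)O1 | intermediate
7 | (4R,5R)-2-[(R)-benzyloxy(2-methyloxazol-4-yl)methyl]-4,5-dicyclohexyl-1,3,2-dioxaborolane | Cc1nc(co1)[C@H](OCc1ccccc1)B1O[C@H](C2CCCCC2)[C@@H](C2CCCCC2)O1 | intermediate
8 | (4R,5R)-2-[(2R)-2-benzyloxy-2-(2-methyloxazol-4-yl)ethyl]-4,5-dicyclohexyl-1,3,2-dioxaborolane | Cc1nc(co1)[C@H](OCc1ccccc1)CB1O[C@H](C2CCCCC2)[C@@H](C2CCCCC2)O1 | intermediate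
9 | (4R,5R)-2-[(1S,3R)-3-benzyloxy-1-chloro-3-(2-methyloxazol-4-yl)propyl]-4,5-dicyclohexyl-1,3,2-dioxaborolane | Cc1nc(co1)[C@H](OCc1ccccc1)C[C@@H](Cl)B1O[C@H](C2CCCCC2)[C@@H](C2CCCCC2)O1 | intermediate
10 | (4R,5R)-2-[(1R,3R)-1,3-bis(benzyloxy)-3-(2-methyloxazol-4-yl)propyl]-4,5-dicyclohexyl-1,3,2-dioxaborolane | Cc1nc(co1)[C@H](OCc1ccccc1)C[C@H](OCc1ccccc1)B1O[C@H](C2CCCCC2)[C@@H](C2CCCCC2)O1 | intermediate
11 | (4R,5R)-2-[(1S,2S,4R)-2,4-bis(benzyloxy)-1-chloro-4-(2-methyloxazol-4-yl)butyl]-4,5-dicyclohexyl-1,3,2-dioxaborolane | Cc1nc(co1)[C@H](OCc1ccccc1)C[C@H](OCc1ccccc1)[C@@H](Cl)B1O[C@H](C2CCCCC2)[C@@H](C2CCCCC2)O1 | intermediate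
12 | (4R,5R)-2-[(1R,2S,4R)-1,2,4-tris(benzyloxy)-4-(2-methyloxazol-4-yl)butyl]-4,5-dicyclohexyl-1,3,2-dioxaborolane | Cc1nc(co1)[C@H](OCc1ccccc1)C[C@H](OCc1ccccc1)[C@H](OCc1ccccc1)B1O[C@H](C2CCCCC2)[C@@H](C2CCCCC2)O1 | intermediate
13 | (4R,5R)-2-[(1S,2S,3S,5R)-2,3,5-tris(benzyloxy)-1-chloro-5-(2-methyloxazol-4-yl)pentyl]-4,5-dicyclohexyl-1,3,2-dioxaborolane | Cc1nc(co1)[C@H](OCc1ccccc1)C[C@H](OCc1ccccc1)[C@H](OCc1ccccc1)[C@@H](Cl)B1O[C@H](C2CCCCC2)[C@@H](C2CCCCC2)O1 | intermediate
14 | (4R,5R)-2-[(2S,3R,4S,6R)-3,4,6-tris(benzyloxy)-6-(2-methyloxazol-4-yl)hexan-2-yl]-4,5-dicyclohexyl-1,3,2-dioxaborolane | Cc1nc(co1)[C@H](OCc1ccccc1)C[C@H](OCc1ccccc1)[C@H](OCc1ccccc1)[C@H](C)B1O[C@H](C2CCCCC2)[C@@H](C2CCCCC2)O1 | intermediate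
15 | (2S,3R,4S,6R)-3,4,6-tris(benzyloxy)-6-(2-methyloxazol-4-yl)hexan-2-ol | O[C@@H](C)[C@@H](OCc1ccccc1)[C@@H](OCc1ccccc1)C[C@@H](OCc1ccccc1)c1coc(C)n1 | intermediate
16 | 5-bromooxazole | Brc1cnco1 | starting material
17 | lithium (2S,3R,4S,6R)-3,4,6-tris(benzyloxy)-6-[2-(lithiomethyl)oxazol-4-yl]hexan-2-olate | [Li]O[C@@H](C)[C@@H](OCc1ccccc1)[C@@H](OCc1ccccc1)C[C@@H](OCc1ccccc1)c1coc(C[Li])n1 | intermediate
18 | lithium (2S,3R,4S,6R)-3,4,6-tris(benzyloxy)-6-{2-[(chlorozincio)methyl]oxazol-4-yl}hexan-2-olate | [Li]O[C@@H](C)[C@@H](OCc1ccccc1)[C@@H](OCc1ccccc1)C[C@@H](OCc1ccccc1)c1coc(C[Zn]Cl)n1 | intermediate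
19 | (2S,3R,4S,6R)-3,4,6-tris(benzyloxy)-6-[2-(oxazol-5-ylmethyl)oxazol-4-yl]hexan-2-ol | O[C@@H](C)[C@@H](OCc1ccccc1)[C@@H](OCc1ccccc1)C[C@@H](OCc1ccccc1)c1coc(Cc2cnco2)n1 | intermediate
20 | palmitoyl chloride (hexadecanoyl chloride) | CCCCCCCCCCCCCCCC(Cl)=O | starting material
21 | (2S,3R,4S,6R)-3,4,6-tris(benzyloxy)-6-[2-(oxazol-5-ylmethyl)oxazol-4-yl]hexan-2-yl hexadecanoate | CCCCCCCCCCCCCCCC(=O)O[C@@H](C)[C@@H](OCc1ccccc1)[C@@H](OCc1ccccc1)C[C@@H](OCc1ccccc1)c1coc(Cc2cnco2)n1 | intermediate
22 | (2S,3S,4S,6R)-3,4,6-trihydroxy-6-[2-(oxazol-5-ylmethyl)oxazol-4-yl]hexan-2-yl hexadecanoate | CCCCCCCCCCCCCCCC(=O)O[C@@H](C)[C@@H](O)[C@@H](O)C[C@@H](O)c1coc(Cc2cnco2)n1 | target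

Total step count: 5 (step 2 comprises five telescoped homologation cycles and one oxidation). Longest linear sequence: 5 steps, from 1 to 22.

Steps most likely to fail

Step 2. In the first cycle the carbenoid may be lost to metalation of ring A (2-methyl group or C5–H), or boron may be lost from 5 before the borate forms. The fallback reaches the same borate with the roles reversed. Dichloromethyllithium and B(OiPr)3, followed by anhydrous HCl, should give diisopropyl (dichloromethyl)boronate F1. Diol 2 converts F1 by transesterification into (4R,5R)-2-(dichloromethyl)-4,5-dicyclohexyl-1,3,2-dioxaborolane F2. The magnesium compound 3, generated from 1 as in step 1, is added to F2 in THF at −78 °C to give the chloromagnesium (dichloromethyl)(2-methyloxazol-4-yl)borate F3. ZnCl2 then triggers the 1,2-shift to 6. This fallback sets out from 1 and 2, avoids both the isolated boronate 5 and the exposure of ring A to the carbenoid, and comes back to the route at 6, from which the cycles of step 2 continue.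

Step 3. The cross-coupling may stall through ligation of palladium by the amine and the azoles or through slow transmetalation. It may also run on to a second arylation at the newly acidic methylene, or the C5 alkoxide may be oxidised by the arylpalladium species. The fallback builds ring B instead of coupling it. The dilithiated species 17, formed from 15 as in step 3, is quenched with DMF to give 2-{4-[(1R,3S,4R,5S)-1,3,4-tris(benzyloxy)-5-hydroxyhexyl]oxazol-2-yl}acetaldehyde F4. The crude aldehyde is treated with p-toluenesulfonylmethyl isocyanide and K2CO3 in MeOH at reflux (van Leusen oxazole synthesis). The cycloadduct (2S,3R,4S,6R)-3,4,6-tris(benzyloxy)-6-{2-[(4-tosyl-4,5-dihydrooxazol-5-yl)methyl]oxazol-4-yl}hexan-2-ol F5 loses p-toluenesulfinate to give the aromatic ring B. This fallback sets out from 15 and comes back at 19.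

Step 5. Hydrogenolysis may overrun to cleavage of the heterobenzylic C1–O bond or be slowed by binding of the two oxazoles to the metal, and the acyl group may shift to the freed C4 hydroxyl during a long reaction. The fallback is a non-reductive Lewis-acid debenzylation: 21 is treated with BCl3 and pentamethylbenzene in CH2Cl2 at −78 °C and quenched cold with MeOH. It sets out from 21 and comes back at 22 without any new compound.

Further compounds
F1 | step 2 | diisopropyl (dichloromethyl)boronate | ClC(Cl)B(OC(C)C)OC(C)C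
F2 | step 2 | (4R,5R)-2-(dichloromethyl)-4,5-dicyclohexyl-1,3,2-dioxaborolane | ClC(Cl)B1O[C@H](C2CCCCC2)[C@@H](C2CCCCC2)O1
F3 | step 2 | chloromagnesium (4R,5R)-4,5-dicyclohexyl-2-(dichloromethyl)-2-(2-methyloxazol-4-yl)-1,3,2-dioxaborolan-2-uide | Cc1nc(co1)[B-]1(C(Cl)Cl)O[C@H](C2CCCCC2)[C@@H](C2CCCCC2)O1.[Mg+]Cl
F4 | step 3 | 2-{4-[(1R,3S,4R,5S)-1,3,4-tris(benzyloxy)-5-hydroxyhexyl]oxazol-2-yl}acetaldehyde | O[C@@H](C)[C@@H](OCc1ccccc1)[C@@H](OCc1ccccc1)C[C@@H](OCc1ccccc1)c1coc(CC=O)n1
F5 | step 3 | (2S,3R,4S,6R)-3,4,6-tris(benzyloxy)-6-{2-[(4-tosyl-4,5-dihydrooxazol-5-yl)methyl]oxazol-4-yl}hexan-2-ol | O[C@@H](C)[C@@H](OCc1ccccc1)[C@@H](OCc1ccccc1)C[C@@H](OCc1ccccc1)c1coc(CC2OC=NC2S(=O)(=O)c2ccc(C)cc2)n1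
F0 | step 5 | none | none
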